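## Analysis of the target

The target 21 is a 2-arylbenzofuran: a furan ring fused to a benzo ring (ring A, C3a to C7a), with a 2,4-dihydroxyphenyl group (ring B) at C2 and a formyl group at C3. Ring A is substituted at every carbon except C7: a free hydroxyl at C4, a 3-methylbut-2-enyl (prenyl) chain at C5 and a methoxy group at C6. There is no stereocenter and the prenyl double bond has no E/Z isomers, so the problem is one of regiochemistry and functional-group tolerance. The sensitive groups are the aldehyde, three free phenols on an electron-rich π-system, and above all the prenyl chain ortho to the C4 hydroxyl, which closes to a dimethylchroman ring under protic or strong Lewis acid and excludes hydrogenolysis and most oxidants. Two things are hard: placing ring B at C2 and a one-carbon unit at C3 of a fully substituted furan (electrophilic formylation of a preformed 4,6-dioxygenated 2-arylbenzofuran would have to choose between C3 and the equally activated C7), and telling the C4 oxygen from the C6 oxygen. The strategy rests on C3, which is bonded to C2, C3a and the formyl carbon: C2 and C3 can be the ketone and aldehyde carbons of a ring B arylglyoxal, the formyl carbon can come from nitromethane (10), and C3a with O1 can be the ortho carbon and hydroxyl of a ring A phenol. The formyl oxygen at C3 lies peri to the C4 oxygen, and this is what later allows the C4 methyl ether to be singled out.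

## Retrosynthetic reasoning

**Silyl ethers (21 ⇒ 20).** The last bonds cut are the two O–Si bonds on ring B, leading back to bis(triisopropylsilyl) ether 20. Ring B must be masked from the start: a free 2'-hydroxyl would add to the nitroalkene of the key step and close a six-membered oxygen ring, and a free resorcinol would compete with ring A as a carbon nucleophile. The mask must come off without acid (the C4 hydroxyl and the C5 prenyl chain cyclise) and without hydrogenation (the alkene). Fluoride-labile triisopropylsilyl ethers meet both demands and are bulky enough to pass through amine base, sulfonic acid and aqueous buffer.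

**O4–methyl bond (20 ⇒ 19).** The C4 hydroxyl is traced back to the methyl ether in 4,6-dimethyl ether 19. Both ring A oxygens are carried as methyl ethers because the ring A phenol 6 is then mirror-symmetric, with two equivalent ortho carbons. The two methoxy groups become different only once the furan and the formyl group exist: the C4 methoxy is peri to the formyl oxygen and squeezed between C3a and C5, whereas the C6 methoxy has no such neighbour. The forward step must cleave only the chelated ether with a mild magnesium Lewis acid, without touching the silyl ethers or closing the new hydroxyl onto the prenyl chain.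

**Formyl group (19 ⇒ 16).** The aldehyde is traced back to the nitromethyl group of 16; no skeletal bond is cut. The nitromethyl group holds the formyl carbon at the correct oxidation level but is not electrophilic, so in the ring closure the phenol oxygen can only attack the ketone, which fixes ring B at C2. The forward step must be a reductive, buffered Nef reaction, since oxidative or strongly acidic variants would attack the prenyl alkene and the electron-rich rings.

**Furan ring (16 ⇒ 9 + 10 + 6).** Three bonds are cut at once: C3–CH2NO2, C3–C3a and O1–C2. This gives glyoxal 9 (2,4-bis(triisopropylsilyloxy)phenylglyoxal), nitromethane 10 and phenol 6 (3,5-dimethoxy-4-prenylphenol). C3 is the only atom from which three simple fragments radiate, so the cut is fully convergent and avoids any later C3-versus-C7 functionalisation. In the forward direction 10 must add to the aldehyde carbon of 9 and the adduct 11 must be dehydrated, through mesylate 12, to nitroenone 13 before 6 is admitted. Then 6 must attack through an ortho carbon at the alkene carbon bearing the aroyl group to give 14, the phenol oxygen must close on the ketone to give hemiketal 15, and water must be lost to give 16.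

**Ring A phenol (6 ⇒ 5 ⇒ 2 + 3 ⇒ 1).** The C4–CH2 bond of 6 is cut, via silyl ether 5, into aryllithium 4 and prenyl bromide 3. Aryllithium 4 comes from silyl ether 2 of 3,5-dimethoxyphenol 1 by deprotonation between the two methoxy groups. Cutting here uses the one position of 1 that both methoxy groups activate towards metalation, and the bulky silyl group keeps the base away from the other two ring carbons. The forward alkylation must occur at the primary terminus of 3.

**Glyoxal (9 ⇒ 8 ⇒ 7).** The aldehyde carbon of 9 is the acetyl methyl carbon of ketone 8, the bis-silyl ether of 2,4-dihydroxyacetophenone 7. Only a C–H oxidation and two O-silylations are needed, so this arm is two steps from a commodity ketone.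

## Alternatives that were turned down

**Alternative 1:** Ring A is taken apart instead of the furan. The bonds C7–C7a, C3a–C4, C4–C5 and C6–C7 are formed in a Danheiser benzannulation between furyl diazomethyl ketone A1 and alkynyl methyl ether A2. On irradiation A1 undergoes Wolff rearrangement to a furylketene, which adds to A2 in a [2+2] fashion. Four-electron ring opening and six-electron closure onto the free furan carbon, followed by tautomerisation, give phenol ester A3. For it: the C4 hydroxyl arrives free and the C6 oxygen as its methyl ether in one event, with regiochemistry set by the polarity of ketene and ynol ether. On this point it is stronger than the chosen route, which needs a selective demethylation. Against it: A1 is a trisubstituted furan carrying a diazoacetyl group and A2 is a sensitive ynol ether, each needing its own multistep synthesis. The photochemical step generates carbene and ketene next to an electron-rich trisubstituted alkene, and the electrocyclisation must engage an aromatic furan bond flanked by an ester. The ester of A3 must then be reduced and re-oxidised to the aldehyde, and the acetal groups on ring B removed with acid when the C4 hydroxyl already sits beside the prenyl chain. The chosen route is shorter, needs no photochemistry, carries C3 at the aldehyde oxidation level and ends with fluoride instead of acid.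

**Alternative 2:** The bonds C2–C3 and O1–C2 are formed in a [4+1] annulation between ortho-nitrovinyl phenol A4 and ring B benzylsulfonium salt A5. The ylide of A5 adds to the alkene carbon of A4 attached to ring A, and the phenoxide then displaces the sulfide to give trans-dihydrobenzofuran A6. For it: this annulation type is precedented, mild and trans-selective, and it installs the same nitromethyl group at C3. The propargylic ether at O4 of A6 could later be semihydrogenated and rearranged (aromatic Claisen) to deliver the C5 prenyl chain and the free C4 hydroxyl together, so O4 and O6 are distinguished by construction. On precedent and on that point it is stronger than the chosen route. Against it: A6 is at the dihydro level, so two stereocenters are made only to be erased by a dehydrogenation that must spare the acidic nitromethyl group and the electron-rich rings. There follow a Nef reaction, a semihydrogenation, a thermal rearrangement in the presence of the aldehyde, and acidic acetal removal beside the ortho-prenyl phenol. A4 itself needs a phloroglucinol aldehyde with three differently substituted oxygens. The chosen route reaches the aromatic furan directly, brings the prenyl group in intact and is several steps shorter; it pays for this with an unprecedented key step.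

**Alternative 3:** The C2–C1' bond is formed intramolecularly through an ester tether between the C3 carboxyl and the ring B oxygen. A palladium–phosphine catalyst with carbonate base and a carboxylic acid additive inserts into the C–Br bond of aryl ester A7 and arylates the benzofuran C2–H by concerted metalation–deprotonation, closing the six-membered lactone of coumestan A8. For it: every step is precedented, the tether makes the arylation regiospecific, and the lactone carbon and oxygen become the formyl carbon and the 2'-hydroxyl. On reliability it is stronger than the chosen route. Against it: A7 requires a 2-unsubstituted benzofuran-3-carboxylic acid that already carries the full ring A pattern with differentiated oxygens, so the real difficulty is only moved into a long synthesis of that acid. After the coupling the lactone must be reduced and the benzylic alcohol selectively re-oxidised beside a free phenol, and an acetal must again be removed with acid next to the prenyl chain. The chosen route is convergent from three simple pieces and forms three skeletal bonds in one flask.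

Key step: step 6

Remark on the chemistry: 11, 12, 14 and 15 are racemic (15 also a diastereomer mixture) and 17 is an E/Z mixture. All are transient and the target has no stereocenter, so their SMILES carry no stereodescriptors. Glyoxal 9 is taken into step 6 as the water-free dicarbonyl.

## Route

**Step 1**
Reactants: 1 3,5-dimethoxyphenol
Product: 2 (3,5-dimethoxyphenoxy)triisopropylsilane
Conditions: TIPSCl, imidazole, DMF, rt
Reagents that add atoms: triisopropylsilyl chloride, CC(C)[Si](Cl)(C(C)C)C(C)C
Why: Silylation of an unhindered phenol with a silyl chloride and imidazole; the bulky triisopropylsilyl group shields both ring carbons next to the silyloxy group from the base of step 2 and is slow to migrate to carbon.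

**Step 2**
Reactants: 2 (3,5-dimethoxyphenoxy)triisopropylsilane; 3 prenyl bromide (1-bromo-3-methylbut-2-ene)
Product: 5 [3,5-dimethoxy-4-(3-methylbut-2-enyl)phenoxy]triisopropylsilane, via aryllithium 4 (not isolated)
Conditions: n-BuLi, TMEDA, Et2O, 0 °C → rt; CuBr·SMe2 (10 mol %), 3, −40 → 0 °C
Reagents that add atoms: none
Why: Directed ortho-metalation: the carbon between the two methoxy groups is acidified and coordinated by both, while the carbons beside the silyloxy group are screened, so deprotonation should give 4. Copper-catalysed alkylation of 4 with the primary allylic bromide 3 should occur at the unhindered CH2 terminus (SN2) and give the linear prenyl arene.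

**Step 3**
Reactants: 5 [3,5-dimethoxy-4-(3-methylbut-2-enyl)phenoxy]triisopropylsilane
Product: 6 3,5-dimethoxy-4-(3-methylbut-2-enyl)phenol
Conditions: Bu4NF, THF, 0 °C; AcOH
Reagents that add atoms: none
Why: Fluoride desilylation of an aryl silyl ether, which leaves the prenyl alkene and the methyl ethers untouched; the acetic acid quench returns the neutral phenol.

**Step 4**
Reactants: 7 2,4-dihydroxyacetophenone
Product: 8 1-[2,4-bis(triisopropylsilyloxy)phenyl]ethanone
Conditions: TIPSCl, imidazole, DMAP (cat.), DMF, 50 °C
Reagents that add atoms: triisopropylsilyl chloride, CC(C)[Si](Cl)(C(C)C)C(C)C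
Why: Silylation of both phenols; the hydrogen-bonded 2-hydroxyl is slower and is driven by excess reagent, DMAP and mild heating. The chloride/imidazole system, unlike a silyl triflate with amine base, avoids silyl enol ether formation at the methyl ketone.

**Step 5**
Reactants: 8 1-[2,4-bis(triisopropylsilyloxy)phenyl]ethanone
Product: 9 2,4-bis(triisopropylsilyloxy)phenylglyoxal
Conditions: SeO2, 1,4-dioxane, H2O (2 equiv), 90 °C; then toluene azeotrope
Reagents that add atoms: selenium dioxide, O=[Se]=O
Why: Riley oxidation: SeO2 oxidises the enolisable methyl group of an aryl methyl ketone to the aldehyde through ene reaction and [2,3]-shift of the enol selenite. Aryl silyl ethers of this bulk should survive the weakly acidic medium, and azeotropic drying delivers the water-free dicarbonyl for step 6.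

**Step 6**
Reactants: 9 2,4-bis(triisopropylsilyloxy)phenylglyoxal; 10 nitromethane; 6 3,5-dimethoxy-4-(3-methylbut-2-enyl)phenol
Product: 16 2-[2,4-bis(triisopropylsilyloxy)phenyl]-4,6-dimethoxy-5-(3-methylbut-2-enyl)-3-(nitromethyl)benzofuran, via Henry adduct 11 (not isolated), via mesylate 12 (not isolated), via β-nitroenone 13 (not isolated), via Friedel–Crafts adduct 14 (not isolated), via cyclic hemiketal 15 (not isolated)
Conditions: 10 (1.05 equiv), Et3N (cat.), CH2Cl2, 0 °C; Ms2O, Et3N, −20 → 0 °C; 6, then CSA, 4 Å MS, 0 → 40 °C
Reagents that add atoms: none
Why: Proposed new method: a telescoped nitroaldol/dehydration/Friedel–Crafts/cyclodehydration cascade in which catalytic Et3N adds the nitronate of 10 to the aldehyde carbon of 9 (far more electrophilic than the hindered aryl ketone) to give 11, mesylation and E1cB loss of methanesulfonate from 12 give the (E)-β-nitroenone 13, and an ortho carbon of 6 then attacks the alkene carbon that is β to the nitro group and α to the ketone to give 14. The phenol oxygen of 14 adds to the ketone in a 5-exo-trig closure to hemiketal 15, and acid-catalysed loss of water aromatises the furan ring to 16. The closest known reaction types are the one-pot condensation of arylglyoxals with 2,2-dimethyl-1,3-dioxane-4,6-dione and phenols to 2-arylbenzofuran-3-ylacetic acids, the Friedel–Crafts addition of electron-rich arenes to β-nitroenones and β-nitroacrylates, and the cyclodehydration of 2-hydroxybenzyl ketones to benzofurans; new is their combination, with nitromethane as the one-carbon partner. Regiochemistry on the acceptor is secured by the nitro group, the stronger of the two acceptors, which takes up the developing charge as a nitronate only when attack occurs at the aroyl-bearing carbon. Regiochemistry on the donor is secured by 6 itself: its para position carries the prenyl group and its two ortho carbons are equivalent, each activated by three oxygen substituents. Admitting 6 only after 13 has formed keeps it away from free 9, whose direct adduct with a phenol would close to a benzofuranone, and making the medium acidic once the amine is consumed suppresses base-induced loss of the nitro group from 14; methanesulfonic anhydride is used so that no chloride, and hence no HCl, is present to add to the prenyl alkene. The ring can close only at the ketone because the nitromethyl carbon is not electrophilic, which fixes ring B at C2. No stereocenter survives: those of 11, 12, 14 and 15 are racemic and are erased on the way to 16.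

**Step 7**
Reactants: 16 2-[2,4-bis(triisopropylsilyloxy)phenyl]-4,6-dimethoxy-5-(3-methylbut-2-enyl)-3-(nitromethyl)benzofuran
Product: 19 2-[2,4-bis(triisopropylsilyloxy)phenyl]-4,6-dimethoxy-5-(3-methylbut-2-enyl)benzofuran-3-carbaldehyde, via oxime 17 (not isolated), via imine 18 (not isolated)
Conditions: TiCl3 (aq.), NH4OAc, THF/H2O, rt
Reagents that add atoms: water, O
Why: Reductive Nef reaction (McMurry variant): the acidic heteroarylmethyl nitro group enters its aci form in the acetate buffer and is deoxygenated by trivalent titanium through oxime 17 to the N–H imine 18, which hydrolyses to the aldehyde. The buffered, non-oxidising medium spares the prenyl alkene, the electron-rich benzofuran and the silyl ethers, and no free hydroxyl yet lies beside the prenyl chain.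

**Step 8**
Reactants: 19 2-[2,4-bis(triisopropylsilyloxy)phenyl]-4,6-dimethoxy-5-(3-methylbut-2-enyl)benzofuran-3-carbaldehyde
Product: 20 2-[2,4-bis(triisopropylsilyloxy)phenyl]-4-hydroxy-6-methoxy-5-(3-methylbut-2-enyl)benzofuran-3-carbaldehyde
Conditions: MgI2·OEt2, toluene/Et2O, 60 °C; aqueous work-up
Reagents that add atoms: none
Why: Chelation-assisted cleavage of an aryl methyl ether beside a carbonyl: magnesium bridges the formyl oxygen and the peri C4 methoxy oxygen, and iodide removes the activated methyl group by SN2. The C6 methoxy group has no chelation partner and lies in the ring plane, whereas the C4 methoxy group is flanked on both sides and twisted, which also raises its basicity; the mild Lewis acid should neither add to nor cyclise the prenyl chain.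

**Step 9**
Reactants: 20 2-[2,4-bis(triisopropylsilyloxy)phenyl]-4-hydroxy-6-methoxy-5-(3-methylbut-2-enyl)benzofuran-3-carbaldehyde
Product: 21 2-(2,4-dihydroxyphenyl)-4-hydroxy-6-methoxy-5-(3-methylbut-2-enyl)benzofuran-3-carbaldehyde
Conditions: Bu4NF, AcOH, THF, 0 °C
Reagents that add atoms: none
Why: Fluoride desilylation of the two aryl silyl ethers; acetic acid buffers the phenoxides so that the aldehyde is not exposed to strong base, and no acid strong enough to close the C4 hydroxyl onto the prenyl chain is present.

## Compound list

1 | 3,5-dimethoxyphenol | COc1cc(O)cc(OC)c1 | starting material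
2 | (3,5-dimethoxyphenoxy)triisopropylsilane | COc1cc(O[Si](C(C)C)(C(C)C)C(C)C)cc(OC)c1 | intermediate
3 | prenyl bromide (1-bromo-3-methylbut-2-ene) | CC(C)=CCBr | starting material
4 | [2,6-dimethoxy-4-(triisopropylsilyloxy)phenyl]lithium | [Li]c1c(OC)cc(O[Si](C(C)C)(C(C)C)C(C)C)cc1OC | intermediate
5 | [3,5-dimethoxy-4-(3-methylbut-2-enyl)phenoxy]triisopropylsilane | COc1cc(O[Si](C(C)C)(C(C)C)C(C)C)cc(OC)c1CC=C(C)C | intermediate
6 | 3,5-dimethoxy-4-(3-methylbut-2-enyl)phenol | COc1cc(O)cc(OC)c1CC=C(C)C | intermediate
7 | 2,4-dihydroxyacetophenone | CC(=O)c1ccc(O)cc1O | starting material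
8 | 1-[2,4-bis(triisopropylsilyloxy)phenyl]ethanone | CC(=O)c1ccc(O[Si](C(C)C)(C(C)C)C(C)C)cc1O[Si](C(C)C)(C(C)C)C(C)C | intermediate
9 | 2,4-bis(triisopropylsilyloxy)phenylglyoxal | O=CC(=O)c1ccc(O[Si](C(C)C)(C(C)C)C(C)C)cc1O[Si](C(C)C)(C(C)C)C(C)C | intermediate
10 | nitromethane | C[N+](=O)[O-] | starting material
11 | 1-[2,4-bis(triisopropylsilyloxy)phenyl]-2-hydroxy-3-nitropropan-1-one (racemic) | O=C(C(O)C[N+](=O)[O-])c1ccc(O[Si](C(C)C)(C(C)C)C(C)C)cc1O[Si](C(C)C)(C(C)C)C(C)C | intermediate
12 | 1-[2,4-bis(triisopropylsilyloxy)phenyl]-3-nitro-1-oxopropan-2-yl methanesulfonate (racemic) | CS(=O)(=O)OC(C[N+](=O)[O-])C(=O)c1ccc(O[Si](C(C)C)(C(C)C)C(C)C)cc1O[Si](C(C)C)(C(C)C)C(C)C | intermediate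
13 | (E)-1-[2,4-bis(triisopropylsilyloxy)phenyl]-3-nitroprop-2-en-1-one | O=C(/C=C/[N+](=O)[O-])c1ccc(O[Si](C(C)C)(C(C)C)C(C)C)cc1O[Si](C(C)C)(C(C)C)C(C)C | intermediate
14 | 1-[2,4-bis(triisopropylsilyloxy)phenyl]-2-[6-hydroxy-2,4-dimethoxy-3-(3-methylbut-2-enyl)phenyl]-3-nitropropan-1-one (racemic) | COc1cc(O)c(C(C[N+](=O)[O-])C(=O)c2ccc(O[Si](C(C)C)(C(C)C)C(C)C)cc2O[Si](C(C)C)(C(C)C)C(C)C)c(OC)c1CC=C(C)C | intermediate
15 | 2-[2,4-bis(triisopropylsilyloxy)phenyl]-4,6-dimethoxy-5-(3-methylbut-2-enyl)-3-(nitromethyl)-2,3-dihydrobenzofuran-2-ol (racemic, diastereomer mixture) | COc1cc2OC(O)(c3ccc(O[Si](C(C)C)(C(C)C)C(C)C)cc3O[Si](C(C)C)(C(C)C)C(C)C)C(C[N+](=O)[O-])c2c(OC)c1CC=C(C)C | intermediate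
16 | 2-[2,4-bis(triisopropylsilyloxy)phenyl]-4,6-dimethoxy-5-(3-methylbut-2-enyl)-3-(nitromethyl)benzofuran | COc1cc2oc(-c3ccc(O[Si](C(C)C)(C(C)C)C(C)C)cc3O[Si](C(C)C)(C(C)C)C(C)C)c(C[N+](=O)[O-])c2c(OC)c1CC=C(C)C | intermediate
17 | 2-[2,4-bis(triisopropylsilyloxy)phenyl]-4,6-dimethoxy-5-(3-methylbut-2-enyl)benzofuran-3-carbaldehyde oxime (E/Z mixture) | COc1cc2oc(-c3ccc(O[Si](C(C)C)(C(C)C)C(C)C)cc3O[Si](C(C)C)(C(C)C)C(C)C)c(C=NO)c2c(OC)c1CC=C(C)C | intermediate
18 | 1-{2-[2,4-bis(triisopropylsilyloxy)phenyl]-4,6-dimethoxy-5-(3-methylbut-2-enyl)benzofuran-3-yl}methanimine | COc1cc2oc(-c3ccc(O[Si](C(C)C)(C(C)C)C(C)C)cc3O[Si](C(C)C)(C(C)C)C(C)C)c(C=N)c2c(OC)c1CC=C(C)C | intermediate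
19 | 2-[2,4-bis(triisopropylsilyloxy)phenyl]-4,6-dimethoxy-5-(3-methylbut-2-enyl)benzofuran-3-carbaldehyde | COc1cc2oc(-c3ccc(O[Si](C(C)C)(C(C)C)C(C)C)cc3O[Si](C(C)C)(C(C)C)C(C)C)c(C=O)c2c(OC)c1CC=C(C)C | intermediate
20 | 2-[2,4-bis(triisopropylsilyloxy)phenyl]-4-hydroxy-6-methoxy-5-(3-methylbut-2-enyl)benzofuran-3-carbaldehyde | COc1cc2oc(-c3ccc(O[Si](C(C)C)(C(C)C)C(C)C)cc3O[Si](C(C)C)(C(C)C)C(C)C)c(C=O)c2c(O)c1CC=C(C)C | intermediate
21 | 2-(2,4-dihydroxyphenyl)-4-hydroxy-6-methoxy-5-(3-methylbut-2-enyl)benzofuran-3-carbaldehyde | COc1cc2oc(-c3ccc(O)cc3O)c(C=O)c2c(O)c1CC=C(C)C | target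

## Step count and risks

Total: 9 steps. Longest linear sequence: 7 steps (steps 1–3 and 6–9); the glyoxal arm contributes steps 4 and 5.

**Step 6 (key step, Proposed new method).** The most likely failure is in the Friedel–Crafts stage: the very electrophilic nitroenone 13 may oligomerise or be O-alkylated by the phenol before carbon attack. Residual amine may also trigger elimination of the nitro group from 14 instead of cyclodehydration. If the acid is raised to compensate, silyl ethers may be lost or the prenyl alkene hydrated. The fallback sets out from 9 and 6 and comes back at 19, using only known chemistry. The established telescoped condensation of an arylglyoxal, 2,2-dimethyl-1,3-dioxane-4,6-dione and a phenol (Et3N, MeCN, rt; then AcOH, reflux) should give 2-{2-[2,4-bis(triisopropylsilyloxy)phenyl]-4,6-dimethoxy-5-(3-methylbut-2-enyl)benzofuran-3-yl}acetic acid F1 with loss of acetone and CO2. Its dianion (LiN(i-Pr)2, THF, −78 °C) is hydroxylated with O2 and P(OEt)3 to the racemic 2-hydroxy acid F2 (2-hydroxy-2-{2-[2,4-bis(triisopropylsilyloxy)phenyl]-4,6-dimethoxy-5-(3-methylbut-2-enyl)benzofuran-3-yl}acetic acid). Oxidative decarboxylation with Pb(OAc)4 (CH2Cl2, rt) then gives aldehyde 19, which bypasses steps 6 and 7.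

**Step 8.** The magnesium chelate between the formyl oxygen and O4 is seven-membered, weaker than the six-membered chelates of ortho-acyl anisoles. Cleavage may therefore be sluggish, and forcing it risks loss of selectivity between the two methoxy groups, closure of the freed hydroxyl onto the prenyl chain, or silyl loss. The fallback sets out from 19 and comes back at 20. Both ring A methyl ethers are cleaved (BCl3, n-Bu4NI, CH2Cl2, −78 → 0 °C) to give 2-[2,4-bis(triisopropylsilyloxy)phenyl]-4,6-dihydroxy-5-(3-methylbut-2-enyl)benzofuran-3-carbaldehyde F3. Only the C6 hydroxyl is then re-methylated under Mitsunobu conditions (MeOH, PPh3, DIAD, THF, 0 °C), the hydrogen-bonded, doubly flanked C4 hydroxyl being the poorer partner. The exhaustive cleavage is itself the weak point of this fallback, since boron halides can also attack the prenyl chain.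

**Step 7.** The reduction may stall at the oxime, the aldoxime may dehydrate to a nitrile, or insufficient buffering of the acidic TiCl3 solution may hydrolyse silyl ethers. The fallback sets out from 16 and comes back at 19. The nitro group is reduced only to the oxime with SnCl2, PhSH and Et3N (MeCN, rt), oxime 17 is isolated, and the oxime is exchanged with aqueous glyoxylic acid (THF, rt) to free aldehyde 19. No new compound is made.

**Step 5.** Hot aqueous selenous acid may strip the silyl ether ortho to the ketone, or oxidation may run on to the arylglyoxylic acid. The fallback sets out from 8 and comes back at 9. α-Bromination with PhNMe3Br3 (THF, 0 °C) gives 2-bromo-1-[2,4-bis(triisopropylsilyloxy)phenyl]ethanone F4, and Kornblum oxidation (DMSO, NaHCO3, rt) converts it to glyoxal 9.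

**Step 2.** The allylic bromide may be attacked at its tertiary terminus (allylic transposition), or metalation may stray to a carbon beside the silyloxy group and be followed by silyl migration. The fallback sets out from 2 (through 4) and comes back at 5, and it answers the first of these problems only. Aryllithium 4 is quenched with allyl bromide, which has no regiochemical ambiguity, to give (4-allyl-3,5-dimethoxyphenoxy)triisopropylsilane F5. Cross-metathesis with 2-methylbut-2-ene (second-generation Grubbs catalyst, CH2Cl2, 40 °C) then turns the allyl group into the prenyl group of 5.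

## Further compounds

F1 | step 6 | 2-{2-[2,4-bis(triisopropylsilyloxy)phenyl]-4,6-dimethoxy-5-(3-methylbut-2-enyl)benzofuran-3-yl}acetic acid | COc1cc2oc(-c3ccc(O[Si](C(C)C)(C(C)C)C(C)C)cc3O[Si](C(C)C)(C(C)C)C(C)C)c(CC(=O)O)c2c(OC)c1CC=C(C)C
F2 | step 6 | 2-hydroxy-2-{2-[2,4-bis(triisopropylsilyloxy)phenyl]-4,6-dimethoxy-5-(3-methylbut-2-enyl)benzofuran-3-yl}acetic acid (racemic) | COc1cc2oc(-c3ccc(O[Si](C(C)C)(C(C)C)C(C)C)cc3O[Si](C(C)C)(C(C)C)C(C)C)c(C(O)C(=O)O)c2c(OC)c1CC=C(C)C
F3 | step 8 | 2-[2,4-bis(triisopropylsilyloxy)phenyl]-4,6-dihydroxy-5-(3-methylbut-2-enyl)benzofuran-3-carbaldehyde | Oc1cc2oc(-c3ccc(O[Si](C(C)C)(C(C)C)C(C)C)cc3O[Si](C(C)C)(C(C)C)C(C)C)c(C=O)c2c(O)c1CC=C(C)C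
F0 | step 7 | none | none
F4 | step 5 | 2-bromo-1-[2,4-bis(triisopropylsilyloxy)phenyl]ethanone | O=C(CBr)c1ccc(O[Si](C(C)C)(C(C)C)C(C)C)cc1O[Si](C(C)C)(C(C)C)C(C)C
F5 | step 2 | (4-allyl-3,5-dimethoxyphenoxy)triisopropylsilane | C=CCc1c(OC)cc(O[Si](C(C)C)(C(C)C)C(C)C)cc1OC
A1 | alternative 1 | methyl 2-[2,4-bis(methoxymethoxy)phenyl]-5-(2-diazoacetyl)furan-3-carboxylate | COC(=O)c1cc(C(=O)C=[N+]=[N-])oc1-c1ccc(OCOC)cc1OCOC
A2 | alternative 1 | 1-methoxy-5-methylhex-4-en-1-yne | COC#CCC=C(C)C
A3 | alternative 1 | methyl 2-[2,4-bis(methoxymethoxy)phenyl]-4-hydroxy-6-methoxy-5-(3-methylbut-2-enyl)benzofuran-3-carboxylate | COc1cc2oc(-c3ccc(OCOC)cc3OCOC)c(C(=O)OC)c2c(O)c1CC=C(C)C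
A4 | alternative 2 | 5-methoxy-3-(2-methylbut-3-yn-2-yloxy)-2-[(E)-2-nitroethenyl]phenol | COc1cc(O)c(/C=C/[N+](=O)[O-])c(OC(C)(C)C#C)c1
A5 | alternative 2 | [2,4-bis(methoxymethoxy)benzyl]dimethylsulfonium bromide | C[S+](C)Cc1ccc(OCOC)cc1OCOC.[Br-]
A6 | alternative 2 | trans-2-[2,4-bis(methoxymethoxy)phenyl]-6-methoxy-4-(2-methylbut-3-yn-2-yloxy)-3-(nitromethyl)-2,3-dihydrobenzofuran (racemic, one enantiomer drawn) | COc1cc2O[C@@H](c3ccc(OCOC)cc3OCOC)[C@H](C[N+](=O)[O-])c2c(OC(C)(C)C#C)c1
A7 | alternative 3 | 2-bromo-5-(triisopropylsilyloxy)phenyl 6-methoxy-4-(methoxymethoxy)-5-(3-methylbut-2-enyl)benzofuran-3-carboxylate | COc1cc2occ(C(=O)Oc3cc(O[Si](C(C)C)(C(C)C)C(C)C)ccc3Br)c2c(OCOC)c1CC=C(C)C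
A8 | alternative 3 | 9-methoxy-7-(methoxymethoxy)-8-(3-methylbut-2-enyl)-3-(triisopropylsilyloxy)benzofuro[3,2-c]chromen-6-one (protected coumestan) | COc1cc2oc3-c4ccc(O[Si](C(C)C)(C(C)C)C(C)C)cc4OC(=O)c3c2c(OCOC)c1CC=C(C)C
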